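**Retrosynthetic overview**

1. In ring A the exocyclic methylene carbon (a 1,1‑disubstituted alkene carbon, C1) is bonded directly to the carbinol carbon (C2). This C1–C2 bond is cut to an alkenylchromium (from a 1‑iodoethenyl group on the spiro carbon) and a tethered aldehyde; ring A closes last, 6‑exo.
2. The vinyl bromide (C3=C4–Br) comes after ring closure from the C4 ketone, carried through the closure as its dioxolane, by enol triflate formation and nickel‑catalysed triflate‑to‑bromide exchange.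
3. The aldehyde arm is grown from a 2‑methylbut‑3‑en‑2‑yl group (cleavage, allylation, oxidation, ketalisation, cleavage). The iodoalkene comes from an ester through an alkyne and haloboration.
4. Ring B is the cyclohexane of the starting material. Its stereocentres come from amide‑base desymmetrisation of a 4,4‑disubstituted cyclohexanone (quaternary carbon), α‑bromination (CHBr), and axial methyl addition followed by retentive deoxychlorination (C(Cl)Me).
5. The two adjacent quaternary carbons (future spiro carbon and CMe2) are joined first, by Ireland–Claisen rearrangement of a prenyl ester.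

Key step: step 17

Remark 1: The sense of induction of the lithium amide in step 4 is taken from the 4‑tert‑butylcyclohexanone model and that of the sulfonamide ligand in step 17 from intermolecular alkenyl iodide–aldehyde couplings; the mirror‑image reagent would be used if either sense proved opposite.
Remark 2: Monocyclic intermediates are numbered from the quaternary ring carbon (C1); CHBr is C3 and C(Cl)Me is C4. Compound 1 (the ethylene ketal of 4‑oxocyclohexanecarboxylic acid) is taken as a catalogue compound.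

**Route**

Step 1
Reactants: 1 1,4‑dioxaspiro[4.5]decane‑8‑carboxylic acid; 2 3‑methylbut‑2‑en‑1‑ol (prenol)
Product: 3 3‑methylbut‑2‑en‑1‑yl 1,4‑dioxaspiro[4.5]decane‑8‑carboxylate
Conditions: EDC·HCl, DMAP (cat.), CH2Cl2, 0 °C → rt
Reagents that add atoms: prenol (2), CC(C)=CCO
Why: Carbodiimide (Steglich‑type) esterification joins the acid and the primary allylic alcohol under neutral conditions that leave the dioxolane intact; no stereocentre is formed.

Step 2
Reactants: 3 prenyl ester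
Product: 7 1‑(2‑methylbut‑3‑en‑2‑yl)‑4‑oxocyclohexane‑1‑carboxylic acid, via silyl ketene acetal 4 (not isolated), via trimethylsilyl ester 5 (not isolated), via ketal acid 6 (not isolated)
Conditions: LiN(i‑Pr)2 (LDA), THF, −78 °C; Me3SiCl, −78 °C → rt, then 70 °C; then 2 M HCl, THF, rt
Reagents that add atoms: water, O
Why: Ireland–Claisen rearrangement of the ketene silyl acetal of a prenyl ester forms the bond between the two fully substituted carbons by a [3,3] shift that tolerates the crowding, and the acidic work‑up frees both the acid and the ring ketone; the product is achiral.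

Step 3
Reactants: 7 keto acid
Product: 8 methyl 1‑(2‑methylbut‑3‑en‑2‑yl)‑4‑oxocyclohexane‑1‑carboxylate
Conditions: MeI, K2CO3, DMF, rt
Reagents that add atoms: iodomethane, CI
Why: O‑Alkylation of the carboxylate (SN2 at methyl) is insensitive to crowding at the acyl carbon, and K2CO3 is too weak to enolise the ketone.

Step 4
Reactants: 8 keto ester
Product: 9 methyl (1R)‑1‑(2‑methylbut‑3‑en‑2‑yl)‑4‑(trimethylsilyloxy)cyclohex‑3‑ene‑1‑carboxylate
Conditions: (R,R)‑bis(1‑phenylethyl)amine·HCl, n‑BuLi (2 equiv), THF (gives the lithium amide with LiCl); Me3SiCl (internal quench), then 8, −100 → −78 °C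
Reagents that add atoms: chlorotrimethylsilane, C[Si](C)(C)Cl
Why: Enantioselective deprotonation of a prochiral 4,4‑disubstituted cyclohexanone by a chiral lithium amide with internal silyl quench (Simpkins–Koga desymmetrisation): the tertiary alkyl group locks the chair with the ester axial, and the (R,R)‑amide should remove one of the two enantiotopic axial α‑protons, which makes C1 a stereocentre of R configuration.

Step 5
Reactants: 9 silyl enol ether
Product: 10 methyl (1R,3S)‑3‑bromo‑1‑(2‑methylbut‑3‑en‑2‑yl)‑4‑oxocyclohexane‑1‑carboxylate (Br trans to the ester)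
Conditions: NBS, NaHCO3, THF, −78 °C
Reagents that add atoms: N‑bromosuccinimide, O=C1CCC(=O)N1Br
Why: Electrophilic α‑bromination of a silyl enol ether places bromine regiospecifically at the enol carbon; the axial ester on C1 shields the syn face, so bromine should enter trans to it and sit equatorial, which is also the more stable epimer.

Step 6
Reactants: 10 bromoketone
Product: 11 methyl (1R,3S,4S)‑3‑bromo‑4‑hydroxy‑4‑methyl‑1‑(2‑methylbut‑3‑en‑2‑yl)cyclohexane‑1‑carboxylate (OH trans to Br, cis to the ester)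
Conditions: AlMe3 (3 equiv), toluene, −78 → 0 °C; aq. KNaC4H4O6
Reagents that add atoms: trimethylaluminium, C[Al](C)C
Why: 1,2‑Addition of excess AlMe3 in a hydrocarbon solvent (one aluminium on oxygen, methyl delivered from a second) favours axial attack on a cyclohexanone, so the hydroxyl should end equatorial, trans to the equatorial bromine, while the hindered methyl ester and the C–Br bond are left alone.

Step 7
Reactants: 11 bromohydrin
Product: 12 methyl (1R,3S,4S)‑3‑bromo‑4‑chloro‑4‑methyl‑1‑(2‑methylbut‑3‑en‑2‑yl)cyclohexane‑1‑carboxylate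
Conditions: SOCl2, CH2Cl2, 0 °C → rt
Reagents that add atoms: thionyl chloride, O=S(Cl)Cl
Why: Deoxychlorination of a tertiary alcohol through its chlorosulfite in a non‑polar, base‑free medium proceeds by ion‑pair return (SNi) and, once the ring twists, by anchimeric assistance of the vicinal bromine; both deliver chloride to the face the oxygen left, so the C–Cl bond should form with retention, trans to bromine.

Step 8
Reactants: 12 bromochloro ester
Product: 13 [(1R,3S,4S)‑3‑bromo‑4‑chloro‑4‑methyl‑1‑(2‑methylbut‑3‑en‑2‑yl)cyclohexyl]methanol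
Conditions: i‑Bu2AlH (3 equiv), CH2Cl2, −78 → 0 °C; aq. KNaC4H4O6
Reagents that add atoms: none
Why: Hydride reduction of the neopentyl ester to the primary alcohol with i‑Bu2AlH, to which alkyl bromide, alkyl chloride and alkene are inert.

Step 9
Reactants: 13 alcohol
Product: 14 (1R,3S,4S)‑3‑bromo‑4‑chloro‑4‑methyl‑1‑(2‑methylbut‑3‑en‑2‑yl)cyclohexane‑1‑carbaldehyde
Conditions: Dess–Martin periodinane, NaHCO3, CH2Cl2, 0 °C → rt
Reagents that add atoms: none
Why: Dess–Martin oxidation gives the aldehyde under buffered, non‑basic conditions; the aldehyde has no α‑hydrogen and cannot epimerise.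

Step 10
Reactants: 14 aldehyde
Product: 15 (1S,3S,4S)‑3‑bromo‑4‑chloro‑1‑ethynyl‑4‑methyl‑1‑(2‑methylbut‑3‑en‑2‑yl)cyclohexane (same spatial arrangement; descriptor changes by priority)
Conditions: dimethyl (1‑diazo‑2‑oxopropyl)phosphonate, K2CO3, MeOH, 0 °C → rt
Reagents that add atoms: dimethyl (1‑diazo‑2‑oxopropyl)phosphonate, COP(=O)(OC)C(=[N+]=[N-])C(C)=O
Why: Seyferth–Gilbert homologation (Ohira–Bestmann variant) converts the non‑enolisable aldehyde into the terminal alkyne under mild carbonate conditions; the equatorial halides have no anti‑periplanar hydrogen, so E2 loss should be slow.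

Step 11
Reactants: 15 alkyne
Product: 17 (1R,3S,4S)‑3‑bromo‑4‑chloro‑1‑(1‑iodoethenyl)‑4‑methyl‑1‑(2‑methylbut‑3‑en‑2‑yl)cyclohexane, via alkenylborane 16 (not isolated)
Conditions: B‑iodo‑9‑BBN, pentane/CH2Cl2, −20 → 0 °C; then AcOH, 0 °C → rt
Reagents that add atoms: B‑iodo‑9‑borabicyclo[3.3.1]nonane, IB1C2CCCC1CCC2
Why: Haloboration of a terminal alkyne with B‑iodo‑9‑BBN adds B–I syn with iodine at the internal carbon, and protonolysis of the alkenyl–boron bond with acetic acid leaves the 2‑iodo‑1‑alkene; the reagent has no B–H bond and does not touch the vinyl group.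

Step 12
Reactants: 17 iodoalkene
Product: 19 2‑[(1R,3S,4S)‑3‑bromo‑4‑chloro‑1‑(1‑iodoethenyl)‑4‑methylcyclohexyl]‑2‑methylpropanal, via diol 18 (not isolated)
Conditions: OsO4 (cat.), NaIO4, 2,6‑lutidine, dioxane/H2O, rt
Reagents that add atoms: osmium tetroxide (catalytic oxygen carrier), O=[Os](=O)(=O)=O; sodium periodate, [Na+].[O-]I(=O)(=O)=O
Why: Lemieux–Johnson oxidation (osmylation, then periodate cleavage) cuts the monosubstituted vinyl group, whereas the electron‑poor and more hindered 1‑iodo‑1,1‑disubstituted alkene reacts with OsO4 much more slowly.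

Step 13
Reactants: 19 aldehyde
Product: 20 2‑[(1R,3S,4S)‑3‑bromo‑4‑chloro‑1‑(1‑iodoethenyl)‑4‑methylcyclohexyl]‑2‑methylhex‑5‑en‑3‑ol (both C3 epimers)
Conditions: CH2=CHCH2MgBr, Et2O, −78 °C; aq. NH4Cl
Reagents that add atoms: allylmagnesium bromide, C=CC[Mg]Br
Why: Allyl Grignard addition through a six‑membered transition state is fast at −78 °C even at a neopentyl aldehyde and outpaces any reaction at the alkenyl iodide or the alkyl halides; the new carbinol centre is left uncontrolled because it is oxidised in the next step.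

Step 14
Reactants: 20 homoallylic alcohol
Product: 21 2‑[(1R,3S,4S)‑3‑bromo‑4‑chloro‑1‑(1‑iodoethenyl)‑4‑methylcyclohexyl]‑2‑methylhex‑5‑en‑3‑one
Conditions: Dess–Martin periodinane, NaHCO3, CH2Cl2, 0 °C → rt
Reagents that add atoms: none
Why: Dess–Martin oxidation gives the β,γ‑unsaturated ketone under buffered conditions that should not move the double bond into conjugation, and it removes the uncontrolled carbinol centre.

Step 15
Reactants: 21 allyl ketone
Product: 22 2‑{2‑[(1R,3S,4S)‑3‑bromo‑4‑chloro‑1‑(1‑iodoethenyl)‑4‑methylcyclohexyl]propan‑2‑yl}‑2‑(prop‑2‑en‑1‑yl)‑1,3‑dioxolane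
Conditions: Me3SiOCH2CH2OSiMe3, TMSOTf (cat.), CH2Cl2, −78 → −20 °C; pyridine quench
Reagents that add atoms: 1,2‑bis(trimethylsilyloxy)ethane, C[Si](C)(C)OCCO[Si](C)(C)C
Why: Noyori ketalisation is aprotic, works at low temperature on hindered ketones and is driven by formation of hexamethyldisiloxane, so the allyl double bond, the tertiary chloride and the alkenyl iodide should remain untouched.

Step 16
Reactants: 22 allyl ketal
Product: 24 [2‑(2‑{(1R,3S,4S)‑3‑bromo‑4‑chloro‑1‑(1‑iodoethenyl)‑4‑methylcyclohexyl}propan‑2‑yl)‑1,3‑dioxolan‑2‑yl]acetaldehyde, via diol 23 (not isolated)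
Conditions: OsO4 (cat.), NaIO4, 2,6‑lutidine, dioxane/H2O, rt
Reagents that add atoms: osmium tetroxide (catalytic oxygen carrier), O=[Os](=O)(=O)=O; sodium periodate, [Na+].[O-]I(=O)(=O)=O
Why: A second Lemieux–Johnson cleavage of the unhindered terminal alkene gives the β‑ketal aldehyde under lutidine‑buffered conditions that spare the dioxolane and the alkenyl iodide.

Step 17
Reactants: 24 iodoalkene aldehyde
Product: 26 ethylene ketal of (2R,6S,9S,10S)‑10‑bromo‑9‑chloro‑2‑hydroxy‑5,5,9‑trimethyl‑1‑methylidenespiro[5.5]undecan‑4‑one, via alkenylchromium dichloride 25 (not isolated)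
Conditions: CrCl2 (6 equiv), (S)‑N‑[2‑(4‑isopropyl‑4,5‑dihydrooxazol‑2‑yl)‑6‑methylphenyl]methanesulfonamide (6.6 equiv), Et3N (6.6 equiv), NiCl2 (0.2 equiv), THF, 25 °C, slow addition of 24 (final 0.01 M); aqueous work‑up
Reagents that add atoms: none
Why: NiCl2 is reduced by CrCl2 to zerovalent nickel, which inserts into the C–I bond of the 2‑iodo‑1‑alkene; transmetallation gives the alkenylchromium dichloride 25 (trivalent chromium), whose carbon adds to the tethered aldehyde. The closest known reaction type is the intramolecular Nozaki–Hiyama–Kishi alkenylation of aldehydes by 2‑iodo‑1‑alkenes, including its sulfonamide‑ligand‑controlled variants. Ring A closes in a 6‑exo‑trig mode (the C=O lies outside the forming ring), and the bond between the methylene‑bearing carbon and the carbinol carbon is made together with the exocyclic methylene and the secondary alcohol. The new carbinol centre (2R) is set by the chiral sulfonamide on chromium, because the spiro carbon tells the two aldehyde faces apart only through the remote Br and Cl of ring B. The step needs selectivity for the C(sp2)–I bond over the secondary C–Br and tertiary C–Cl bonds and for the aldehyde over the ketal: the dioxolane holds the future C–Br alkene carbon at the ketone level so that the alkenyl iodide is the only halide zerovalent nickel inserts into readily, the alkenylchromium has no β‑leaving group, and organochromium reagents are non‑basic and add only to aldehydes.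

Step 18
Reactants: 26 allylic alcohol
Product: 27 ethylene ketal of (2R,6S,9S,10S)‑10‑bromo‑2‑[(tert‑butyldimethylsilyl)oxy]‑9‑chloro‑5,5,9‑trimethyl‑1‑methylidenespiro[5.5]undecan‑4‑one
Conditions: TBSCl, imidazole, DMF, 40 °C
Reagents that add atoms: tert‑butyl(chloro)dimethylsilane, CC(C)(C)[Si](C)(C)Cl
Why: Silylation protects the secondary allylic alcohol as an ether that is a poor leaving group for the later enolate step, under mildly basic conditions that leave the dioxolane intact.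

Step 19
Reactants: 27 silyl ether ketal
Product: 28 (2R,6S,9S,10S)‑10‑bromo‑2‑[(tert‑butyldimethylsilyl)oxy]‑9‑chloro‑5,5,9‑trimethyl‑1‑methylidenespiro[5.5]undecan‑4‑one
Conditions: PPTS, acetone/H2O, 45 °C
Reagents that add atoms: water, O
Why: Acid‑catalysed ketal hydrolysis with a weak acid frees the hindered ketone (relief of strain at the neopentyl ketal carbon) while the secondary TBS ether should survive.

Step 20
Reactants: 28 ketone
Product: 30 (2R,6S,9S,10S)‑10‑bromo‑2‑[(tert‑butyldimethylsilyl)oxy]‑9‑chloro‑5,5,9‑trimethyl‑1‑methylidenespiro[5.5]undec‑3‑en‑4‑yl trifluoromethanesulfonate, via potassium enolate 29 (not isolated)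
Conditions: KN(SiMe3)2, THF, −78 °C; then N‑(5‑chloropyridin‑2‑yl)bis(trifluoromethanesulfonyl)imide (Comins' reagent), −78 → −40 °C
Reagents that add atoms: Comins' reagent, FC(F)(F)S(=O)(=O)N(c1ccc(Cl)cn1)S(=O)(=O)C(F)(F)F
Why: Enol triflate formation: the base can remove a proton only from the CH2 between the carbonyl and the silyloxy carbon (the other α‑carbon is quaternary), and O‑sulfonylation at −78 °C should outpace E1cB loss of the poor silyloxide leaving group.

Step 21
Reactants: 30 enol triflate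
Product: 31 tert‑butyl{[(2R,6S,9S,10S)‑4,10‑dibromo‑9‑chloro‑5,5,9‑trimethyl‑1‑methylidenespiro[5.5]undec‑3‑en‑2‑yl]oxy}dimethylsilane
Conditions: Ni(OAc)2·4H2O (10 mol%), 1,5‑cyclooctadiene, Zn (cat.), LiBr (3 equiv), DMA/THF, rt
Reagents that add atoms: lithium bromide, [Li+].[Br-]
Why: Nickel‑catalysed halogen exchange of enol triflates (insertion of zerovalent nickel into the C–OTf bond, bromide exchange at nickel, C–Br reductive elimination) is a known route to alkenyl bromides, and the C(sp2)–OTf bond is far more reactive towards oxidative addition than the hindered secondary alkyl bromide.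

Step 22
Reactants: 31 silyl ether
Product: 32 (2R,6S,9S,10S)‑4,10‑dibromo‑9‑chloro‑5,5,9‑trimethyl‑1‑methylidenespiro[5.5]undec‑3‑en‑2‑ol (target, CNP0228180.1)
Conditions: Bu4NF, AcOH (1:1), THF, 0 °C → rt
Reagents that add atoms: none
Why: Fluoride‑mediated desilylation buffered with acetic acid frees the doubly allylic alcohol without exposing it to acid (ionisation) or to strong base (elimination in ring B).

**Compound list**

1 | 1,4‑dioxaspiro[4.5]decane‑8‑carboxylic acid | OC(=O)C1CCC2(CC1)OCCO2 | starting material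
2 | 3‑methylbut‑2‑en‑1‑ol (prenol) | CC(C)=CCO | starting material
3 | 3‑methylbut‑2‑en‑1‑yl 1,4‑dioxaspiro[4.5]decane‑8‑carboxylate | CC(C)=CCOC(=O)C1CCC2(CC1)OCCO2 | intermediate
4 | 8‑{[(3‑methylbut‑2‑en‑1‑yl)oxy](trimethylsilyloxy)methylidene}‑1,4‑dioxaspiro[4.5]decane | CC(C)=CCOC(O[Si](C)(C)C)=C1CCC2(CC1)OCCO2 | intermediate (not isolated)
5 | trimethylsilyl 8‑(2‑methylbut‑3‑en‑2‑yl)‑1,4‑dioxaspiro[4.5]decane‑8‑carboxylate | C=CC(C)(C)C1(C(=O)O[Si](C)(C)C)CCC2(CC1)OCCO2 | intermediate (not isolated)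
6 | 8‑(2‑methylbut‑3‑en‑2‑yl)‑1,4‑dioxaspiro[4.5]decane‑8‑carboxylic acid | C=CC(C)(C)C1(C(=O)O)CCC2(CC1)OCCO2 | intermediate (not isolated)
7 | 1‑(2‑methylbut‑3‑en‑2‑yl)‑4‑oxocyclohexane‑1‑carboxylic acid | C=CC(C)(C)C1(C(=O)O)CCC(=O)CC1 | intermediate
8 | methyl 1‑(2‑methylbut‑3‑en‑2‑yl)‑4‑oxocyclohexane‑1‑carboxylate | COC(=O)C1(C(C)(C)C=C)CCC(=O)CC1 | intermediate
9 | methyl (1R)‑1‑(2‑methylbut‑3‑en‑2‑yl)‑4‑(trimethylsilyloxy)cyclohex‑3‑ene‑1‑carboxylate | COC(=O)[C@]1(C(C)(C)C=C)CCC(O[Si](C)(C)C)=CC1 | intermediate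
10 | methyl (1R,3S)‑3‑bromo‑1‑(2‑methylbut‑3‑en‑2‑yl)‑4‑oxocyclohexane‑1‑carboxylate | COC(=O)[C@]1(C(C)(C)C=C)CCC(=O)[C@@H](Br)C1 | intermediate
11 | methyl (1R,3S,4S)‑3‑bromo‑4‑hydroxy‑4‑methyl‑1‑(2‑methylbut‑3‑en‑2‑yl)cyclohexane‑1‑carboxylate | COC(=O)[C@]1(C(C)(C)C=C)CC[C@](C)(O)[C@@H](Br)C1 | intermediate
12 | methyl (1R,3S,4S)‑3‑bromo‑4‑chloro‑4‑methyl‑1‑(2‑methylbut‑3‑en‑2‑yl)cyclohexane‑1‑carboxylate | COC(=O)[C@]1(C(C)(C)C=C)CC[C@](C)(Cl)[C@@H](Br)C1 | intermediate
13 | [(1R,3S,4S)‑3‑bromo‑4‑chloro‑4‑methyl‑1‑(2‑methylbut‑3‑en‑2‑yl)cyclohexyl]methanol | OC[C@]1(C(C)(C)C=C)CC[C@](C)(Cl)[C@@H](Br)C1 | intermediate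
14 | (1R,3S,4S)‑3‑bromo‑4‑chloro‑4‑methyl‑1‑(2‑methylbut‑3‑en‑2‑yl)cyclohexane‑1‑carbaldehyde | O=C[C@]1(C(C)(C)C=C)CC[C@](C)(Cl)[C@@H](Br)C1 | intermediate
15 | (1S,3S,4S)‑3‑bromo‑4‑chloro‑1‑ethynyl‑4‑methyl‑1‑(2‑methylbut‑3‑en‑2‑yl)cyclohexane | C#C[C@]1(C(C)(C)C=C)CC[C@](C)(Cl)[C@@H](Br)C1 | intermediate
16 | 9‑[(Z)‑2‑{(1R,3S,4S)‑3‑bromo‑4‑chloro‑4‑methyl‑1‑(2‑methylbut‑3‑en‑2‑yl)cyclohexyl}‑2‑iodoethenyl]‑9‑borabicyclo[3.3.1]nonane | I/C(=C\B1C2CCCC1CCC2)[C@]1(C(C)(C)C=C)CC[C@](C)(Cl)[C@@H](Br)C1 | intermediate (not isolated)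
17 | (1R,3S,4S)‑3‑bromo‑4‑chloro‑1‑(1‑iodoethenyl)‑4‑methyl‑1‑(2‑methylbut‑3‑en‑2‑yl)cyclohexane | C=C(I)[C@]1(C(C)(C)C=C)CC[C@](C)(Cl)[C@@H](Br)C1 | intermediate
18 | 3‑[(1R,3S,4S)‑3‑bromo‑4‑chloro‑1‑(1‑iodoethenyl)‑4‑methylcyclohexyl]‑3‑methylbutane‑1,2‑diol (both C2 epimers) | C=C(I)[C@]1(C(C)(C)C(O)CO)CC[C@](C)(Cl)[C@@H](Br)C1 | intermediate (not isolated)
19 | 2‑[(1R,3S,4S)‑3‑bromo‑4‑chloro‑1‑(1‑iodoethenyl)‑4‑methylcyclohexyl]‑2‑methylpropanal | C=C(I)[C@]1(C(C)(C)C=O)CC[C@](C)(Cl)[C@@H](Br)C1 | intermediate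
20 | 2‑[(1R,3S,4S)‑3‑bromo‑4‑chloro‑1‑(1‑iodoethenyl)‑4‑methylcyclohexyl]‑2‑methylhex‑5‑en‑3‑ol (both C3 epimers) | C=C(I)[C@]1(C(C)(C)C(O)CC=C)CC[C@](C)(Cl)[C@@H](Br)C1 | intermediate
21 | 2‑[(1R,3S,4S)‑3‑bromo‑4‑chloro‑1‑(1‑iodoethenyl)‑4‑methylcyclohexyl]‑2‑methylhex‑5‑en‑3‑one | C=C(I)[C@]1(C(C)(C)C(=O)CC=C)CC[C@](C)(Cl)[C@@H](Br)C1 | intermediate
22 | 2‑{2‑[(1R,3S,4S)‑3‑bromo‑4‑chloro‑1‑(1‑iodoethenyl)‑4‑methylcyclohexyl]propan‑2‑yl}‑2‑(prop‑2‑en‑1‑yl)‑1,3‑dioxolane | C=C(I)[C@]1(C(C)(C)C2(CC=C)OCCO2)CC[C@](C)(Cl)[C@@H](Br)C1 | intermediate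
23 | 3‑[2‑(2‑{(1R,3S,4S)‑3‑bromo‑4‑chloro‑1‑(1‑iodoethenyl)‑4‑methylcyclohexyl}propan‑2‑yl)‑1,3‑dioxolan‑2‑yl]propane‑1,2‑diol (both C2 epimers) | C=C(I)[C@]1(C(C)(C)C2(CC(O)CO)OCCO2)CC[C@](C)(Cl)[C@@H](Br)C1 | intermediate (not isolated)
24 | [2‑(2‑{(1R,3S,4S)‑3‑bromo‑4‑chloro‑1‑(1‑iodoethenyl)‑4‑methylcyclohexyl}propan‑2‑yl)‑1,3‑dioxolan‑2‑yl]acetaldehyde | C=C(I)[C@]1(C(C)(C)C2(CC=O)OCCO2)CC[C@](C)(Cl)[C@@H](Br)C1 | intermediate (key‑step precursor)
25 | dichloro{1‑[(1R,3S,4S)‑3‑bromo‑4‑chloro‑4‑methyl‑1‑{2‑[2‑(2‑oxoethyl)‑1,3‑dioxolan‑2‑yl]propan‑2‑yl}cyclohexyl]ethenyl}chromium | C=C([Cr](Cl)Cl)[C@]1(C(C)(C)C2(CC=O)OCCO2)CC[C@](C)(Cl)[C@@H](Br)C1 | intermediate (not isolated)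
26 | ethylene ketal of (2R,6S,9S,10S)‑10‑bromo‑9‑chloro‑2‑hydroxy‑5,5,9‑trimethyl‑1‑methylidenespiro[5.5]undecan‑4‑one | C=C1[C@H](O)CC3(OCCO3)C(C)(C)[C@]12CC[C@](C)(Cl)[C@@H](Br)C2 | intermediate (key‑step product)
27 | ethylene ketal of (2R,6S,9S,10S)‑10‑bromo‑2‑[(tert‑butyldimethylsilyl)oxy]‑9‑chloro‑5,5,9‑trimethyl‑1‑methylidenespiro[5.5]undecan‑4‑one | C=C1[C@H](O[Si](C)(C)C(C)(C)C)CC3(OCCO3)C(C)(C)[C@]12CC[C@](C)(Cl)[C@@H](Br)C2 | intermediate
28 | (2R,6S,9S,10S)‑10‑bromo‑2‑[(tert‑butyldimethylsilyl)oxy]‑9‑chloro‑5,5,9‑trimethyl‑1‑methylidenespiro[5.5]undecan‑4‑one | C=C1[C@H](O[Si](C)(C)C(C)(C)C)CC(=O)C(C)(C)[C@]12CC[C@](C)(Cl)[C@@H](Br)C2 | intermediate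
29 | potassium (2R,6S,9S,10S)‑10‑bromo‑2‑[(tert‑butyldimethylsilyl)oxy]‑9‑chloro‑5,5,9‑trimethyl‑1‑methylidenespiro[5.5]undec‑3‑en‑4‑olate | C=C1[C@H](O[Si](C)(C)C(C)(C)C)C=C([O-])C(C)(C)[C@]12CC[C@](C)(Cl)[C@@H](Br)C2.[K+] | intermediate (not isolated)
30 | (2R,6S,9S,10S)‑10‑bromo‑2‑[(tert‑butyldimethylsilyl)oxy]‑9‑chloro‑5,5,9‑trimethyl‑1‑methylidenespiro[5.5]undec‑3‑en‑4‑yl trifluoromethanesulfonate | C=C1[C@H](O[Si](C)(C)C(C)(C)C)C=C(OS(=O)(=O)C(F)(F)F)C(C)(C)[C@]12CC[C@](C)(Cl)[C@@H](Br)C2 | intermediate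
31 | tert‑butyl{[(2R,6S,9S,10S)‑4,10‑dibromo‑9‑chloro‑5,5,9‑trimethyl‑1‑methylidenespiro[5.5]undec‑3‑en‑2‑yl]oxy}dimethylsilane | C=C1[C@H](O[Si](C)(C)C(C)(C)C)C=C(Br)C(C)(C)[C@]12CC[C@](C)(Cl)[C@@H](Br)C2 | intermediate
32 | (2R,6S,9S,10S)‑4,10‑dibromo‑9‑chloro‑5,5,9‑trimethyl‑1‑methylidenespiro[5.5]undec‑3‑en‑2‑ol | C=C1[C@H](O)C=C(Br)C(C)(C)[C@]12CC[C@](C)(Cl)[C@@H](Br)C2 | target

**Totals**

Total step count: 22. Longest linear sequence: 22 steps (the route is fully linear from 1).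

**Steps most likely to fail**

Step 7 (deoxychlorination). The chlorosulfite may ionise to a free tertiary cation that is captured on the face syn to bromine or loses a proton, so that the configuration at the chlorine‑bearing carbon is eroded or alkenes form. The fallback sets out from 11 and replaces the open cation by a bridged intermediate. Heating 11 with catalytic TsOH in toluene, with loss of methanol, should close the lactone (6S)‑6‑bromo‑1‑methyl‑4‑(2‑methylbut‑3‑en‑2‑yl)‑2‑oxabicyclo[2.2.2]octan‑3‑one F1, in which the tertiary oxygen is tied to the face of the carboxyl carbon. BCl3 in CH2Cl2 at −78 °C then cleaves the tertiary alkyl–oxygen bond, with chloride handed over from the acyloxyborane on that same face to the bromine‑bridged cation, to give (1R,3S,4S)‑3‑bromo‑4‑chloro‑4‑methyl‑1‑(2‑methylbut‑3‑en‑2‑yl)cyclohexane‑1‑carboxylic acid F2. Methylation with Me3SiCHN2 comes back to the route at 12.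

Step 17 (ring closure). Facial discrimination at the aldehyde may be insufficient, because the ligand has to override a substrate whose two faces differ only through remote substituents, so that both carbinol epimers form. The fallback sets out from 24 and moves the stereocontrol to a separate reduction. Closure without ligand (CrCl2, catalytic NiCl2, DMSO, rt) gives the epimer mixture of the ethylene ketal of (6S,9S,10S)‑10‑bromo‑9‑chloro‑2‑hydroxy‑5,5,9‑trimethyl‑1‑methylidenespiro[5.5]undecan‑4‑one F3. Dess–Martin oxidation gives the 4‑mono(ethylene ketal) of (6R,9S,10S)‑10‑bromo‑9‑chloro‑5,5,9‑trimethyl‑1‑methylidenespiro[5.5]undecane‑2,4‑dione F4. Reduction with (S)‑2‑methyl‑CBS‑oxazaborolidine and catecholborane in toluene at −78 °C, with the alkenyl side acting as the large group, should give the 2R carbinol and comes back to the route at 26.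

Step 21 (triflate‑to‑bromide exchange). The low‑valent nickel may also activate the secondary C–Br bond of ring B (radical formation with loss of the vicinal chloride) or reduce the triflate. The fallback sets out from 30 and makes the C–Br bond by ipso substitution at tin instead of at nickel. Zerovalent palladium (Pd(PPh3)4) with (Me3Sn)2 and LiCl in THF at 60 °C gives tert‑butyl{[(2R,6S,9S,10S)‑10‑bromo‑9‑chloro‑5,5,9‑trimethyl‑1‑methylidene‑4‑(trimethylstannyl)spiro[5.5]undec‑3‑en‑2‑yl]oxy}dimethylsilane F5. Bromodestannylation with NBS in CH2Cl2/MeCN at 0 °C comes back to the route at 31.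

**Further compounds**

F1 | step 7 | (6S)‑6‑bromo‑1‑methyl‑4‑(2‑methylbut‑3‑en‑2‑yl)‑2‑oxabicyclo[2.2.2]octan‑3‑one | O=C2[C@]1(C(C)(C)C=C)CC[C@](C)(O2)[C@@H](Br)C1
F2 | step 7 | (1R,3S,4S)‑3‑bromo‑4‑chloro‑4‑methyl‑1‑(2‑methylbut‑3‑en‑2‑yl)cyclohexane‑1‑carboxylic acid | OC(=O)[C@]1(C(C)(C)C=C)CC[C@](C)(Cl)[C@@H](Br)C1
F3 | step 17 | ethylene ketal of (6S,9S,10S)‑10‑bromo‑9‑chloro‑2‑hydroxy‑5,5,9‑trimethyl‑1‑methylidenespiro[5.5]undecan‑4‑one (both C2 epimers) | C=C1C(O)CC3(OCCO3)C(C)(C)[C@]12CC[C@](C)(Cl)[C@@H](Br)C2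
F4 | step 17 | 4‑mono(ethylene ketal) of (6R,9S,10S)‑10‑bromo‑9‑chloro‑5,5,9‑trimethyl‑1‑methylidenespiro[5.5]undecane‑2,4‑dione | C=C1C(=O)CC3(OCCO3)C(C)(C)[C@]12CC[C@](C)(Cl)[C@@H](Br)C2
F5 | step 21 | tert‑butyl{[(2R,6S,9S,10S)‑10‑bromo‑9‑chloro‑5,5,9‑trimethyl‑1‑methylidene‑4‑(trimethylstannyl)spiro[5.5]undec‑3‑en‑2‑yl]oxy}dimethylsilane | C=C1[C@H](O[Si](C)(C)C(C)(C)C)C=C([Sn](C)(C)C)C(C)(C)[C@]12CC[C@](C)(Cl)[C@@H](Br)C2
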